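**Plan**

- Retrosynthesis: the O–CH3 bonds at C5 and C7 are cut first (back to nevadensin). Then O1–C2 (ring C) and C4a–C5 (ring A) are cut, which unfolds the flavone into one linear tetraketo ester. The chain is then cut at C5–C6, C7–C8 and C4a–C8a, back to an aryl butanedione, two methoxyacetyl units and a carbonate carbon.
- Enabling feature: ring A carries oxygen on the alternate carbons C5, C7 and C8a, with the acyl carbon C4 on C4a (an acylphloroglucinol). Its methoxy groups on C6 and C8 fall on the α-carbons of two methoxyacetyl units, and C2–C3–C4 of ring C continue the same chain.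
- Forward: three polyenolate acylations lengthen the chain from the aryl end (C4a–C8a, then C8–C7, then C6–C5). One Claisen/cyclodehydration operation closes ring A and then ring C, and a double O-methylation finishes.
- Stereochemistry: the target is achiral. The methoxy-bearing methines of the chain are epimerisable and become sp2 carbons of ring A, so nothing has to be controlled.

Key step: step 4

Remark: polycarbonyl compounds are drawn as keto tautomers (they are largely enolised and their methoxy methines are configurationally labile, so no descriptors are given); lithium polyenolates, the tetrahedral amide adducts and magnesium chelates are treated as metallated forms of the numbered compounds, and LiN(iPr)2 is taken from a commercial solution.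

**Route**

Step 1
Reactants: 1 1-(4-methoxyphenyl)butane-1,3-dione; 2 N,2-dimethoxy-N-methylacetamide
Product: 3 6-methoxy-1-(4-methoxyphenyl)hexane-1,3,5-trione
Conditions: LiN(iPr)2 (2.1 equiv), THF, 0 °C; then 2 (1.0 equiv), −78 to 0 °C; cold 1 M HCl
Reagents that add atoms: none
Why: Two equivalents of amide base should give the 1,3-dianion of the β-diketone, whose terminal methyl carbanion is C-acylated by the N-methoxy-N-methylamide (Weinreb acylation of a β-diketone dianion), and because the chelated tetrahedral adduct survives until the acidic quench, neither a second addition nor proton transfer to unreacted dianion is expected.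

Step 2
Reactants: 3 6-methoxy-1-(4-methoxyphenyl)hexane-1,3,5-trione; 2 N,2-dimethoxy-N-methylacetamide
Product: 4 6,8-dimethoxy-1-(4-methoxyphenyl)octane-1,3,5,7-tetraone
Conditions: LiN(iPr)2 (3.2 equiv), THF, 0 °C; then 2 (1.05 equiv), −78 to 0 °C; cold 1 M HCl, used without delay
Reagents that add atoms: none
Why: The aryl end has no α-hydrogen, so the third deprotonation can only occur at the methoxymethyl terminus, and Weinreb acylation of that 1,3,5-trianion (polyanion acylation of a triketone) should place the first methoxy branch between two carbonyls.

Step 3
Reactants: 4 6,8-dimethoxy-1-(4-methoxyphenyl)octane-1,3,5,7-tetraone; 5 dimethyl carbonate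
Product: 6 methyl 2,4-dimethoxy-9-(4-methoxyphenyl)-3,5,7,9-tetraoxononanoate
Conditions: LiN(iPr)2 (5 equiv), THF, 0 °C; then (MeO)2CO (1.5 equiv), −78 to 0 °C; cold 1 M HCl
Reagents that add atoms: none
Why: Four equivalents of base should give the tetraanion, whose only non-stabilised carbanion is the terminal methoxymethyl carbon, and its C-acylation by dimethyl carbonate (Claisen-type carboxylation of a polyketone polyanion) installs the ester, the fifth equivalent of base taking up the acidic proton of the new β-keto ester so that no tetraanion is lost by proton transfer.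

Step 4
Reactants: 6 methyl 2,4-dimethoxy-9-(4-methoxyphenyl)-3,5,7,9-tetraoxononanoate
Product: 9 5,7-dihydroxy-6,8-dimethoxy-2-(4-methoxyphenyl)chromen-4-one (nevadensin), via acylphloroglucinol diketone 7 (not isolated), via cyclic hemiketal 8 (not isolated)
Conditions: Mg(OMe)2 (8 equiv), degassed MeOH, 25 to 65 °C, Ar; then conc. HCl to pH 1, 65 °C
Reagents that add atoms: none
Why: Mg(OMe)2 should turn 6 into a chelated polyenolate in which every ketone is enolised and the ester carbon (chain C1, the future C5) is the only electrophile left, so the carbon between the chain C5 and C7 carbonyls (the future C4a) attacks it in a 6-exo-trig Claisen (Dieckmann-type) closure, methoxide leaves and enolisation gives acylphloroglucinol 7 with both methoxy groups in place. After acidification a ring A hydroxyl ortho to the acyl group adds to the protonated aryl ketone (6-exo-trig) to give hemiketal 8, and loss of water forms O1–C2 and the pyranone ring C. The closest known reactions are the base-induced Claisen cyclisation of 3,5,7-triketo esters to acylphloroglucinols and the acid cyclodehydration of 2-hydroxydibenzoylmethanes used in the Baker–Venkataraman flavone synthesis. No stereocentre is created, since the two methoxy methines become sp2 carbons and the hemiketal carbon is lost on dehydration. The step needs Claisen rather than aldol folding: the methoxy groups on chain C2 and C4 make aldol adducts from those carbons quaternary, non-aromatisable and therefore reversible, and the one aromatisable aldol (the future C3 methylene onto the chain C3 ketone) is disfavoured because that ketone lies between two branched carbons and is held as a magnesium enolate chelate. Ring A is symmetric about its acyl axis, so either ortho hydroxyl closes ring C to the same flavone.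

Step 5
Reactants: 9 5,7-dihydroxy-6,8-dimethoxy-2-(4-methoxyphenyl)chromen-4-one
Product: 10 tangeretin, 5,6,7,8-tetramethoxy-2-(4-methoxyphenyl)chromen-4-one
Conditions: Me2SO4 (6 equiv), K2CO3 (8 equiv), acetone, reflux, 24–48 h; aq NH3 quench
Reagents that add atoms: dimethyl sulfate, COS(=O)(=O)OC
Why: Williamson O-methylation of both phenols, in which the C7 hydroxyl should react readily and the hydrogen-bonded C5 hydroxyl requires the excess reagent and long reflux usual for 5-hydroxyflavones, while the flavone core and the existing methyl ethers are inert.

**Compound list**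

1 | 1-(4-methoxyphenyl)butane-1,3-dione | COc1ccc(C(=O)CC(C)=O)cc1 | starting material
2 | N,2-dimethoxy-N-methylacetamide | COCC(=O)N(C)OC | starting material
3 | 6-methoxy-1-(4-methoxyphenyl)hexane-1,3,5-trione | COc1ccc(C(=O)CC(=O)CC(=O)COC)cc1 | intermediate
4 | 6,8-dimethoxy-1-(4-methoxyphenyl)octane-1,3,5,7-tetraone (C6 epimerisable) | COc1ccc(C(=O)CC(=O)CC(=O)C(OC)C(=O)COC)cc1 | intermediate
5 | dimethyl carbonate | COC(=O)OC | starting material
6 | methyl 2,4-dimethoxy-9-(4-methoxyphenyl)-3,5,7,9-tetraoxononanoate (epimerisable mixture) | COc1ccc(C(=O)CC(=O)CC(=O)C(OC)C(=O)C(OC)C(=O)OC)cc1 | intermediate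
7 | 1-(2,4,6-trihydroxy-3,5-dimethoxyphenyl)-3-(4-methoxyphenyl)propane-1,3-dione | COc1ccc(C(=O)CC(=O)c2c(O)c(OC)c(O)c(OC)c2O)cc1 | intermediate
8 | 2,5,7-trihydroxy-6,8-dimethoxy-2-(4-methoxyphenyl)-2,3-dihydrochromen-4-one (racemic hemiketal) | COc1ccc(C2(O)CC(=O)c3c(O)c(OC)c(O)c(OC)c3O2)cc1 | intermediate
9 | 5,7-dihydroxy-6,8-dimethoxy-2-(4-methoxyphenyl)chromen-4-one (nevadensin) | COc1ccc(-c2cc(=O)c3c(O)c(OC)c(O)c(OC)c3o2)cc1 | intermediate
10 | tangeretin, 5,6,7,8-tetramethoxy-2-(4-methoxyphenyl)chromen-4-one | COc1ccc(-c2cc(=O)c3c(OC)c(OC)c(OC)c(OC)c3o2)cc1 | target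

**Step count**

Total steps: 5. Longest linear sequence: 5 steps (1 → 3 → 4 → 6 → 9 → 10).

**Steps most likely to fail and fallbacks**

Step 4 (highest risk). Three processes could defeat the fold:
- it may take the aldol course, the future C3 methylene adding to the chain C3 ketone;
- it may end in O-cyclisation to a pyranone or lactone, or methoxide may cleave the polyketo chain by retro-Claisen before ring A closes;
- the electron-rich phloroglucinol may be oxidised by air under base.

The fallback lowers the oxidation level of the chain so that the competing carbon nucleophile and the aryl ketone no longer exist. It sets out from Weinreb amide 2. The lithium enolate of commercial (E)-4-(4-methoxyphenyl)but-3-en-2-one F1 (LiN(iPr)2, THF, −78 °C) would be acylated by 2 to (E)-1-methoxy-6-(4-methoxyphenyl)hex-5-ene-2,4-dione F2. The dianion of F2 and a second equivalent of 2 would give (E)-1,3-dimethoxy-8-(4-methoxyphenyl)oct-7-ene-2,4,6-trione F3, and the trianion of F3 with dimethyl carbonate 5 would give methyl (E)-2,4-dimethoxy-9-(4-methoxyphenyl)-3,5,7-trioxonon-8-enoate F4. Mg(OMe)2 in methanol should then close ring A by the same Claisen mode, the known folding of a cinnamoyl triketo ester, to give (E)-1-(2,4,6-trihydroxy-3,5-dimethoxyphenyl)-3-(4-methoxyphenyl)prop-2-en-1-one F5. Catalytic I2 in DMSO at 120 °C should cyclise F5 through racemic 5,7-dihydroxy-6,8-dimethoxy-2-(4-methoxyphenyl)chroman-4-one F6 and dehydrogenate it. Ring A has no free position for iodination. This comes back to the route at nevadensin 9.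

Step 3. The fourth deprotonation may be incomplete, the new β-keto ester may quench unreacted tetraanion by proton transfer, and the polyketone may undergo aldol cyclisation during the quench. The fallback sets out from tetraketone 4 and separates carboxylation from ester formation. The tetraanion would be trapped with CO2 gas at −78 °C, where the carboxylate product cannot protonate remaining tetraanion, and cold acidification would give 2,4-dimethoxy-9-(4-methoxyphenyl)-3,5,7,9-tetraoxononanoic acid F7. Kept cold to avoid decarboxylation, F7 would be esterified at once with TMSCHN2 in toluene/MeOH at 0 °C, the carboxylic acid reacting much faster than the enols. This comes back to the route at ester 6.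

Step 2. Trianion formation at the methoxy-substituted terminus may be slow, the carbanion may enolise the acyl donor instead of adding to it, and the tetraketone may self-cyclise on work-up. The fallback sets out from triketone 3 and replaces acylation by aldol addition and oxidation. The trianion would be added to methoxyacetaldehyde (MeOCH2CHO) at −78 °C to give 7-hydroxy-6,8-dimethoxy-1-(4-methoxyphenyl)octane-1,3,5-trione F8 as a diastereomer mixture. IBX in EtOAc at reflux, a known oxidation of β-hydroxy ketones to β-diketones, would then return to tetraketone 4.

**Further compounds**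

F1 | step 4 | (E)-4-(4-methoxyphenyl)but-3-en-2-one (commercial) | COc1ccc(/C=C/C(C)=O)cc1
F2 | step 4 | (E)-1-methoxy-6-(4-methoxyphenyl)hex-5-ene-2,4-dione | COCC(=O)CC(=O)/C=C/c1ccc(OC)cc1
F3 | step 4 | (E)-1,3-dimethoxy-8-(4-methoxyphenyl)oct-7-ene-2,4,6-trione | COCC(=O)C(OC)C(=O)CC(=O)/C=C/c1ccc(OC)cc1
F4 | step 4 | methyl (E)-2,4-dimethoxy-9-(4-methoxyphenyl)-3,5,7-trioxonon-8-enoate | COC(=O)C(OC)C(=O)C(OC)C(=O)CC(=O)/C=C/c1ccc(OC)cc1
F5 | step 4 | (E)-1-(2,4,6-trihydroxy-3,5-dimethoxyphenyl)-3-(4-methoxyphenyl)prop-2-en-1-one | COc1ccc(/C=C/C(=O)c2c(O)c(OC)c(O)c(OC)c2O)cc1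
F6 | step 4 | 5,7-dihydroxy-6,8-dimethoxy-2-(4-methoxyphenyl)chroman-4-one (racemic) | COc1ccc(C2CC(=O)c3c(O)c(OC)c(O)c(OC)c3O2)cc1
F7 | step 3 | 2,4-dimethoxy-9-(4-methoxyphenyl)-3,5,7,9-tetraoxononanoic acid | COc1ccc(C(=O)CC(=O)CC(=O)C(OC)C(=O)C(OC)C(=O)O)cc1
F8 | step 2 | 7-hydroxy-6,8-dimethoxy-1-(4-methoxyphenyl)octane-1,3,5-trione (diastereomer mixture) | COc1ccc(C(=O)CC(=O)CC(=O)C(OC)C(O)COC)cc1
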